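## The problem

Diplotrin A (21) is an achiral flavonol methyl ether: a 4H-chromen-4-one with a methoxyl at C3, methoxyls at C7 and C8 of ring A, and C2 bonded to C1' of a 2',5'-dihydroxy-4'-methoxyphenyl ring B. There is no stereocentre, so the task is regiochemistry and the timing of functional groups. Ring A is a 1,2,3,4-tetrasubstituted benzene in which O1, the C8 oxygen and the C7 oxygen are contiguous, a pattern that is awkward to reach regioselectively from a benzene precursor. Ring B is a hydroquinone that oxidises easily to the quinone once both hydroxyls are free, so its mask must stay on until the last step and come off without touching four methyl ethers or the C2=C3 double bond. The C2–C1' bond joins two ortho-substituted carbons (the C3 methoxyl on one side, the C2' oxygen on the other). The feature that opens a less usual route is the C6–C7–C8 segment, in which C7 bears oxygen and is bonded to an unsubstituted C6, and C8 sits on C8a. C7 can therefore be the carbonyl carbon of a ketene on a C8 side chain and C5=C6 a vinyl group on C4a, both held cis across the C4a=C8a double bond of a 4-pyranone, so that ring A closes by a six-electron electrocyclization. The pyranone this requires has oxygen at the future C3 and a carbon substituent at the future C8a, which is the substitution pattern of kojic acid (1).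

## Retrosynthesis

**21 ⇒ 20.** The two O–benzyl bonds of ring B are cut first. Benzyl is preferred to acetal or silyl protection because it must survive LiN(iPr)2, Ac2O with Et3N, two Suzuki couplings and K2CO3 in methanol, and because it is removed under neutral conditions. The precursor 20 is no simpler in skeleton, but the oxidisable hydroquinone is hidden for the whole route. The forward step must cleave two aryl benzyl ethers without reducing the chromone.

**20 ⇒ 18 (through potassium phenoxide 19).** The C7 O–methyl bond is cut and replaced by an O–acetyl bond. This is dictated by the ring-forming step, which delivers the C7 oxygen as an acetate. Introducing the C7 oxygen already methylated is not possible, because that oxygen is the ketene oxygen. The forward operation is an acetyl-for-methyl exchange on one oxygen: methanolysis of 18 with K2CO3 leaves the acidic 7-hydroxyl as its potassium salt 19, which is methylated in the same flask.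

**18 ⇒ 13 (the key cut, C6–C7).** Ring A is opened between C6 and C7. Cutting C5–C6 or C7–C8 would leave no carbonyl-type carbon to drive a ring closure. The C6–C7 cut makes C7 a carboxyl carbon (a ketene in the reacting form 15) and C5=C6 a vinyl group. The bicyclic chromone becomes the monocyclic, fully substituted 4-pyranone acid 13. Its single stereocentre (C8, racemic) is irrelevant because it becomes trigonal. The forward reaction must pass from 13 through mixed anhydride 14 to ketene 15 faster than the vinylogous β-keto acid loses carbon dioxide. Ring closure to dienone 16, enolization to phenol 17 and acetylation to 18 should then follow.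

**13 ⇒ 11 (C7–C8).** The carboxyl carbon is removed from the lateral carbon. This is the only C–C bond to C7 besides the one formed in the key step, and the lateral CH2 of 11 is the one acidic site of the molecule. A carbon electrophile can therefore be placed there late, by carboxylation of dienolate 12, without protecting anything. The forward step needs lateral rather than vinyl-terminus capture, and a cold isolation of the acid.

**11 ⇒ 9 + 10, and 9 ⇒ 4 + 8.** The vinyl group (future C5=C6) is cut from pyranone C3 and ring B from pyranone C6. Both are sp2–sp2 bonds suited to Suzuki–Miyaura coupling with vinylboronic ester 10 and arylboronic ester 8. The dihalide 4 carries iodine at C6 and bromine at C3. C6 is the enone β-carbon and the more reactive site toward oxidative addition, so halogen identity and position point the same way when the aryl group is introduced first. The opposite assignment (bromine at C6, iodine at C3, vinyl first) would set the two effects against each other. Halogenating after arylation was rejected because the trialkoxyphenyl ring would compete for the electrophile.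

**4 ⇒ 3 ⇒ 2 ⇒ 1.** The C3–Br bond, the two O–methyl bonds and the C6–I bond are cut in turn, back to kojic acid (1). The order is fixed by reactivity. C6 is halogenated while the 5-hydroxyl is free and directs like a phenol. Both hydroxyls are then methylated. C3, the only ring C–H left, is brominated last. All three oxygens of the future ring C and the future C8 carbon come from 1.

**8 ⇒ 7 ⇒ 6 ⇒ 5.** The C–B bond, the C–Br bond and the two O–benzyl bonds are cut back to 2-methoxyhydroquinone (5). Bromination of the bis-benzyl ether 6 is expected para to the methoxyl, which is the carbon that becomes C1'. No regiochemical decision is therefore left open on ring B.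

## Roads not taken

Alternative 1: The cut is at C2–C1' and C2–C3, with C2 supplied by carbon monoxide (A4). Aryl iodide A2 (1,4-bis(benzyloxy)-2-iodo-5-methoxybenzene), A4 and the magnesium enolate of ketone A3 (1-[3,4-dimethoxy-2-(methoxymethoxy)phenyl]-2-methoxyethan-1-one) would be joined under Pd(dba)2 with a bisphosphine, MgCl2 and Et3N to 1,3-diketone A1. No ring closes in that step. Acid would then remove the acetal and cyclodehydrate A1 to 20, one hydrogenolysis from 21.
- Merits: the ring closure that follows is the classical and very reliable flavone closure. The C3 methoxyl comes in with the methoxyacetyl group. The two fragments are simple benzenes, and the route is probably two to three steps shorter than the chosen one.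
- Weak points: A2 is very electron-rich and ortho-substituted, so acyl–palladium formation competes with direct α-arylation without A4. The enolate is that of an α-alkoxy ketone, and A1 is more acidic than A3 and chelating, which invites O-acylation and catalyst inhibition. A3 still requires a regioselectively made tetrasubstituted benzene.
- Comparison: in length and in the certainty of the ring closure this road is at least equal to the chosen plan. The chosen plan avoids a pressurised toxic gas. It obtains the contiguous O1/C8/C7 pattern from the connectivity of 1 and the closure itself, with no regiochemical step on a benzene ring. Its couplings are ordinary two-component Suzuki reactions.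

Alternative 2: The cut runs through ring B at C1'–C2' and C5'–C6'. 2-Ethynyl-3,7,8-trimethoxychromone A6 and siloxyfuran A7 (tert-butyl[(4-methoxyfuran-2-yl)oxy]dimethylsilane) would undergo Diels–Alder addition to oxanorbornadiene A8. Its bridge opens with aromatization to A5, the 2'-O-silyl ether of 21, and Bu4NF would finish the synthesis.
- Merits: ring B is made with all three oxygens in place and the two hydroxyls differentiated. There are no benzyl ethers and so no hydrogenation next to the flavone double bond. This endgame is milder than that of the chosen plan.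
- Weak points: the alkyne of A6 is activated only vinylogously through C2=C3, and the C3 methoxyl weakens it further. A7 is a hydrolytically labile silyl ketene acetal that may add as a nucleophile in a Michael sense without closing the second bond. A6 presupposes a finished ring A chromone, so the tetrasubstituted ring A problem is only moved, and C2 ethynylation adds steps.
- Comparison: overall length is similar. The chosen plan answers the milder deprotection of this road with a ring B made in three routine steps from 5 and a key step whose regiochemistry cannot vary.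

Alternative 3: The cuts are C4a–C4, C4–C3 and O1–C2, with C4 from A4. Iodophenol A10 (6-iodo-2,3-dimethoxyphenol), A4 and arylacetylene A11 (1,4-bis(benzyloxy)-2-ethynyl-5-methoxybenzene) would combine under PdCl2(PPh3)2 with Et2NH. Carbonylative alkynylation and 6-endo oxa-Michael closure give flavone A9 and close ring C.
- Merits: this is the most convergent entry to the flavone skeleton and the method is well established.
- Weak points: A9 lacks the C3 oxygen. It would have to be introduced afterwards by C3 oxidation and methylation, two further steps on a compound with two electron-rich rings, before 20 is reached. A10 again needs regioselective iodination of a pyrogallol ether. Competing 5-exo closure has to be suppressed.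
- Comparison: the skeleton is reached faster than in the chosen plan, but the correct oxidation level is not, and after the repair the step counts are comparable. The chosen plan carries the C3 oxygen from 1 through the whole route.

Key step: step 10

Remark on numbering: pyranones 2–4, 9 and 11–15 are named with kojic acid numbering (O1; C2 bearing the side-chain carbon; C3; C4=O; C5 bearing oxygen; C6). Flavone numbering is used from 16 on. Pyranone C6, C5, C3 and C2 become flavone C2, C3, C4a and C8a; the lateral carbon becomes C8, the carboxyl carbon C7, and the vinyl carbons C5 and C6. Acid 13 is racemic, and its stereocentre disappears in step 10.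

## Route

Step 1
Reactants: 1 kojic acid (5-hydroxy-2-(hydroxymethyl)-4H-pyran-4-one)
Product: 2 6-iodokojic acid (5-hydroxy-2-(hydroxymethyl)-6-iodo-4H-pyran-4-one)
Conditions: NIS, DMF, 0 °C to rt
Reagents that add atoms: N-iodosuccinimide, O=C1CCC(=O)N1I
Why: Kojic acid reacts like a phenol, so electrophilic iodination takes place at C6, ortho to the free 5-hydroxyl, the usual site of halogenation and Mannich reactions of this pyranone; C3 is far less reactive and mono-iodination should be clean.

Step 2
Reactants: 2 6-iodokojic acid
Product: 3 6-iodo-5-methoxy-2-(methoxymethyl)-4H-pyran-4-one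
Conditions: MeI, Ag2O, DMF, rt, dark
Reagents that add atoms: iodomethane, CI
Why: Purdie-type O-methylation with MeI and Ag2O etherifies the acidic enolic hydroxyl and the primary alcohol in one operation; no free alkoxide is formed, so addition–elimination at the iodine-bearing C6, a vinylogous acyl position, is avoided.

Step 3
Reactants: 3 6-iodo-5-methoxy-2-(methoxymethyl)-4H-pyran-4-one
Product: 4 3-bromo-6-iodo-5-methoxy-2-(methoxymethyl)-4H-pyran-4-one
Conditions: NBS, DMF, rt, dark
Reagents that add atoms: N-bromosuccinimide, O=C1CCC(=O)N1Br
Why: Electrophilic bromination at C3, the β-carbon of the O1–C2=C3 enol ether and the only ring C–H left, as in the 3-halogenation of 2-alkyl-4-pyranones; the polar solvent and exclusion of light disfavour radical bromination of the CH2OMe group.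

Step 4
Reactants: 5 2-methoxyhydroquinone (2-methoxybenzene-1,4-diol)
Product: 6 1,4-bis(benzyloxy)-2-methoxybenzene
Conditions: BnBr, K2CO3, DMF, 60 °C, under argon
Reagents that add atoms: benzyl bromide, BrCc1ccccc1
Why: Williamson etherification of both phenols; air is excluded because the electron-rich hydroquinone anion is easily oxidised.

Step 5
Reactants: 6 1,4-bis(benzyloxy)-2-methoxybenzene
Product: 7 1,4-bis(benzyloxy)-2-bromo-5-methoxybenzene
Conditions: NBS, MeCN, 0 °C
Reagents that add atoms: N-bromosuccinimide, O=C1CCC(=O)N1Br
Why: Electrophilic bromination of a 1,2,4-trialkoxybenzene goes to the carbon para to one alkoxy group and ortho to another, here para to the methoxyl, as with 1,2,4-trimethoxybenzene; the benzyl phenyl rings are far less activated.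

Step 6
Reactants: 7 1,4-bis(benzyloxy)-2-bromo-5-methoxybenzene
Product: 8 2-[2,5-bis(benzyloxy)-4-methoxyphenyl]-4,4,5,5-tetramethyl-1,3,2-dioxaborolane
Conditions: B2pin2, PdCl2(dppf) (cat.), KOAc, 1,4-dioxane, 90 °C
Reagents that add atoms: bis(pinacolato)diboron, CC1(C)OB(OC1(C)C)B1OC(C)(C)C(C)(C)O1
Why: Miyaura borylation of the aryl bromide; the pinacol ester is chosen over the free boronic acid because electron-rich ortho-alkoxy arylboronic acids protodeboronate easily.

Step 7
Reactants: 4 3-bromo-6-iodo-5-methoxy-2-(methoxymethyl)-4H-pyran-4-one; 8 2-[2,5-bis(benzyloxy)-4-methoxyphenyl]-4,4,5,5-tetramethyl-1,3,2-dioxaborolane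
Product: 9 6-[2,5-bis(benzyloxy)-4-methoxyphenyl]-3-bromo-5-methoxy-2-(methoxymethyl)-4H-pyran-4-one
Conditions: Pd(PPh3)4 (cat.), K3PO4, 1,4-dioxane/H2O, 60 °C
Reagents that add atoms: none
Why: Site-selective Suzuki–Miyaura coupling; oxidative addition of zerovalent palladium is much faster at C6–I (an iodide on the enone β-carbon) than at C3–Br (a bromide on the α-carbon), so halogen identity and position both send the aryl group to C6. The moderate temperature and a triarylphosphine ligand keep the bromide intact.

Step 8
Reactants: 9 6-[2,5-bis(benzyloxy)-4-methoxyphenyl]-3-bromo-5-methoxy-2-(methoxymethyl)-4H-pyran-4-one; 10 vinylboronic acid pinacol ester (4,4,5,5-tetramethyl-2-vinyl-1,3,2-dioxaborolane)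
Product: 11 6-[2,5-bis(benzyloxy)-4-methoxyphenyl]-5-methoxy-2-(methoxymethyl)-3-vinyl-4H-pyran-4-one
Conditions: Pd(OAc)2 (cat.), SPhos (2-dicyclohexylphosphino-2',6'-dimethoxybiphenyl), K3PO4, toluene/H2O, 80 °C
Reagents that add atoms: none
Why: Suzuki–Miyaura vinylation of an α-bromoenone-type C–Br bond, routine for 3-bromochromones and 3-bromoflavones; a bulky electron-rich biarylphosphine is used because the bromide is flanked by the carbonyl and the CH2OMe group.

Step 9
Reactants: 11 6-[2,5-bis(benzyloxy)-4-methoxyphenyl]-5-methoxy-2-(methoxymethyl)-3-vinyl-4H-pyran-4-one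
Product: 13 2-{6-[2,5-bis(benzyloxy)-4-methoxyphenyl]-5-methoxy-4-oxo-3-vinyl-4H-pyran-2-yl}-2-methoxyacetic acid (racemic), via lithium dienolate 12 (not isolated)
Conditions: LiN(iPr)2 (1.1 equiv), THF, −78 °C; dry CO2, −78 to −40 °C; 1 M HCl to pH 3, 0 °C; used at once without chromatography
Reagents that add atoms: carbon dioxide, O=C=O
Why: Lateral (vinylogous) deprotonation of the 2-CH2OMe group by LiN(iPr)2 gives extended dienolate 12, as with 2-methyl-4-pyranones and 2-methylchromones. Carboxylation at the lateral carbon is the only capture that restores the pyranone, and it creates the C8 stereocentre without control (racemic), which is of no consequence.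

Step 10
Reactants: 13 2-{6-[2,5-bis(benzyloxy)-4-methoxyphenyl]-5-methoxy-4-oxo-3-vinyl-4H-pyran-2-yl}-2-methoxyacetic acid
Product: 18 2-[2,5-bis(benzyloxy)-4-methoxyphenyl]-3,8-dimethoxy-4-oxo-4H-chromen-7-yl acetate (7-O-acetyl-7-O-demethyl-2',5'-di-O-benzyl diplotrin A), via acetic mixed anhydride 14 (not isolated), via dienylketene 15 (not isolated), via cyclohexadienone 16 (not isolated), via 7-hydroxyflavone 17 (not isolated)
Conditions: Ac2O (excess), Et3N, toluene (dilute), 0 °C, then 60 °C
Reagents that add atoms: acetic anhydride, CC(=O)OC(C)=O
Why: Acetic anhydride converts the triethylammonium carboxylate into mixed anhydride 14; its C8 hydrogen is activated by the anhydride carbonyl and, vinylogously, by the C4 carbonyl, so Et3N removes it and acetate leaves (E1cB) to give alkoxy(dienyl)ketene 15 with C7 as the ketene carbon. The triene C7=C8–C8a=C4a–C5=C6 then undergoes a thermal, disrotatory six-electron electrocyclization that forms the C6–C7 bond and closes the six-membered carbocycle (ring A) as cyclohexa-2,4-dienone 16. Enolization of 16 (C6–H to the C7 oxygen) gives phenol 17, which the excess anhydride acetylates to 18; aromatization makes the sequence irreversible. The closest known reactions are the Ac2O-mediated cyclization of 3,5-dienoic acids and Stobbe half-esters to phenol and naphthol acetates, and the electrocyclization of dienylketenes generated from 4-vinylcyclobutenones. No stereocentre is formed, and the racemic C8 centre of 13 becomes trigonal. Regiochemistry cannot vary, because the ketene and vinyl termini are held cis on the C4a=C8a bond and only one six-membered closure exists. The selectivity the step needs is one of rates: ketene formation must outrun decarboxylation of the vinylogous β-keto acid, which is secured by forming 14 at 0 °C with excess anhydride before warming, and the unimolecular closure must outrun ketene dimerization, which dilution favours.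

Step 11
Reactants: 18 2-[2,5-bis(benzyloxy)-4-methoxyphenyl]-3,8-dimethoxy-4-oxo-4H-chromen-7-yl acetate
Product: 20 2-[2,5-bis(benzyloxy)-4-methoxyphenyl]-3,7,8-trimethoxy-4H-chromen-4-one (2',5'-di-O-benzyl diplotrin A), via potassium flavon-7-olate 19 (not isolated)
Conditions: K2CO3, MeOH, rt; evaporate; MeI, DMF, rt
Reagents that add atoms: iodomethane, CI
Why: Methanolysis of the aryl acetate with K2CO3 in methanol (transesterification) leaves the acidic 7-hydroxyl as potassium phenoxide 19, which is O-methylated by MeI in a Williamson reaction after solvent exchange; benzyl ethers, methyl ethers and the chromone are inert to K2CO3 at room temperature.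

Step 12
Reactants: 20 2-[2,5-bis(benzyloxy)-4-methoxyphenyl]-3,7,8-trimethoxy-4H-chromen-4-one
Product: 21 diplotrin A (2-(2,5-dihydroxy-4-methoxyphenyl)-3,7,8-trimethoxy-4H-chromen-4-one)
Conditions: H2 (1 atm), palladium on carbon (Pd/C), EtOAc/MeOH, rt; work-up under argon
Reagents that add atoms: none
Why: Hydrogenolysis of the two aryl benzyl ethers; the tetrasubstituted, conjugated C2=C3 bond of a flavone is normally untouched at atmospheric pressure. The product is isolated with exclusion of air because the hydroquinone ring is oxidisable.

## Compound list

1 | kojic acid (5-hydroxy-2-(hydroxymethyl)-4H-pyran-4-one) | OCc1cc(=O)c(O)co1 | starting material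
2 | 6-iodokojic acid (5-hydroxy-2-(hydroxymethyl)-6-iodo-4H-pyran-4-one) | OCc1cc(=O)c(O)c(I)o1 | intermediate
3 | 6-iodo-5-methoxy-2-(methoxymethyl)-4H-pyran-4-one | COCc1cc(=O)c(OC)c(I)o1 | intermediate
4 | 3-bromo-6-iodo-5-methoxy-2-(methoxymethyl)-4H-pyran-4-one | COCc1oc(I)c(OC)c(=O)c1Br | intermediate
5 | 2-methoxyhydroquinone | COc1cc(O)ccc1O | starting material
6 | 1,4-bis(benzyloxy)-2-methoxybenzene | COc1cc(OCc2ccccc2)ccc1OCc1ccccc1 | intermediate
7 | 1,4-bis(benzyloxy)-2-bromo-5-methoxybenzene | COc1cc(OCc2ccccc2)c(Br)cc1OCc1ccccc1 | intermediate
8 | 2-[2,5-bis(benzyloxy)-4-methoxyphenyl]-4,4,5,5-tetramethyl-1,3,2-dioxaborolane | COc1cc(OCc2ccccc2)c(B2OC(C)(C)C(C)(C)O2)cc1OCc1ccccc1 | intermediate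
9 | 6-[2,5-bis(benzyloxy)-4-methoxyphenyl]-3-bromo-5-methoxy-2-(methoxymethyl)-4H-pyran-4-one | COCc1oc(-c2cc(OCc3ccccc3)c(OC)cc2OCc2ccccc2)c(OC)c(=O)c1Br | intermediate
10 | vinylboronic acid pinacol ester | C=CB1OC(C)(C)C(C)(C)O1 | starting material
11 | 6-[2,5-bis(benzyloxy)-4-methoxyphenyl]-5-methoxy-2-(methoxymethyl)-3-vinyl-4H-pyran-4-one | COCc1oc(-c2cc(OCc3ccccc3)c(OC)cc2OCc2ccccc2)c(OC)c(=O)c1C=C | intermediate
12 | lithium dienolate of 11 (lithium 6-[2,5-bis(benzyloxy)-4-methoxyphenyl]-5-methoxy-2-(methoxymethylidene)-3-vinyl-2H-pyran-4-olate; not isolated) | C=CC1=C(O[Li])C(OC)=C(c2cc(OCc3ccccc3)c(OC)cc2OCc2ccccc2)OC1=COC | intermediate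
13 | 2-{6-[2,5-bis(benzyloxy)-4-methoxyphenyl]-5-methoxy-4-oxo-3-vinyl-4H-pyran-2-yl}-2-methoxyacetic acid (racemic) | COC(C(=O)O)c1oc(-c2cc(OCc3ccccc3)c(OC)cc2OCc2ccccc2)c(OC)c(=O)c1C=C | intermediate
14 | acetic 2-{6-[2,5-bis(benzyloxy)-4-methoxyphenyl]-5-methoxy-4-oxo-3-vinyl-4H-pyran-2-yl}-2-methoxyacetic anhydride (racemic; not isolated) | COC(C(=O)OC(C)=O)c1oc(-c2cc(OCc3ccccc3)c(OC)cc2OCc2ccccc2)c(OC)c(=O)c1C=C | intermediate
15 | 6-[2,5-bis(benzyloxy)-4-methoxyphenyl]-5-methoxy-2-(1-methoxy-2-oxoethenyl)-3-vinyl-4H-pyran-4-one (dienylketene; not isolated) | COC(=C=O)c1oc(-c2cc(OCc3ccccc3)c(OC)cc2OCc2ccccc2)c(OC)c(=O)c1C=C | intermediate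
16 | 2-[2,5-bis(benzyloxy)-4-methoxyphenyl]-3,8-dimethoxy-6H-chromene-4,7-dione (cyclohexadienone tautomer; not isolated) | COC1=C2OC(c3cc(OCc4ccccc4)c(OC)cc3OCc3ccccc3)=C(OC)C(=O)C2=CCC1=O | intermediate
17 | 2-[2,5-bis(benzyloxy)-4-methoxyphenyl]-7-hydroxy-3,8-dimethoxy-4H-chromen-4-one (not isolated) | COc1c(O)ccc2c1oc(-c1cc(OCc3ccccc3)c(OC)cc1OCc1ccccc1)c(OC)c2=O | intermediate
18 | 2-[2,5-bis(benzyloxy)-4-methoxyphenyl]-3,8-dimethoxy-4-oxo-4H-chromen-7-yl acetate | CC(=O)Oc1ccc2c(c1OC)oc(-c1cc(OCc3ccccc3)c(OC)cc1OCc1ccccc1)c(OC)c2=O | intermediate
19 | potassium 2-[2,5-bis(benzyloxy)-4-methoxyphenyl]-3,8-dimethoxy-4-oxo-4H-chromen-7-olate (not isolated) | COc1c([O-])ccc2c1oc(-c1cc(OCc3ccccc3)c(OC)cc1OCc1ccccc1)c(OC)c2=O.[K+] | intermediate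
20 | 2-[2,5-bis(benzyloxy)-4-methoxyphenyl]-3,7,8-trimethoxy-4H-chromen-4-one | COc1ccc2c(c1OC)oc(-c1cc(OCc3ccccc3)c(OC)cc1OCc1ccccc1)c(OC)c2=O | intermediate
21 | diplotrin A (2-(2,5-dihydroxy-4-methoxyphenyl)-3,7,8-trimethoxy-4H-chromen-4-one) | COc1cc(O)c(-c2oc3c(OC)c(OC)ccc3c(=O)c2OC)cc1O | target

## Step count and least certain steps

Total: 12 steps (nine on the pyranone–flavone line, three for the ring B boronate).
Longest linear sequence: 9 steps (1 → 2 → 3 → 4 → 9 → 11 → 13 → 18 → 20 → 21; the line from 5 through 6, 7 and 8 is equally long).

**Step 10 (key step).** The most likely failure is loss of carbon dioxide from the carboxylate or from 14 before the ketene forms. A second risk is bimolecular consumption of ketene 15 (dimerization, acylation of a second molecule) if the electrocyclization is slower than expected. The fallback avoids the free acid and sets out from 11. Dienolate 12 is generated as in step 9 with two equivalents of LiN(iPr)2 and acylated with diphenyl carbonate to give phenyl 2-{6-[2,5-bis(benzyloxy)-4-methoxyphenyl]-5-methoxy-4-oxo-3-vinyl-4H-pyran-2-yl}-2-methoxyacetate F1. Heating F1 with Et3N in toluene expels phenoxide by E1cB elimination, a recognised route from aryl esters with an acidic α-hydrogen to ketenes. This gives the same ketene 15 and, after ring closure to 16 and tautomerization, phenol 17, which is isolated here. Methylation of 17 with MeI and K2CO3 in DMF, through phenoxide 19, rejoins the route at 20.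

**Step 9.** The likely failures are decarboxylation during acidification and extraction, and carboxylation at the vinyl terminus of the pentadienyl-type anion in place of the lateral carbon. The fallback sets out from 11. Dienolate 12, generated with two equivalents of LiN(iPr)2, is quenched with Boc2O to give tert-butyl 2-{6-[2,5-bis(benzyloxy)-4-methoxyphenyl]-5-methoxy-4-oxo-3-vinyl-4H-pyran-2-yl}-2-methoxyacetate F2, a stable ester that can be purified from regioisomers. Cleavage with CF3CO2H in CH2Cl2 at 0 °C, followed by cold evaporation, releases acid 13 without aqueous work-up, and the route is rejoined at 13.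

**Step 7.** The likely failures are erosion of site selectivity (oxidative addition at C3–Br beside C6–I, leading to double arylation), displacement of the C6 iodide by hydroxide at this vinylogous acyl position, and protodeboronation of 8. The fallback is a Negishi coupling without water or base and sets out from 7 and 4. Bromine–lithium exchange on 7 with n-BuLi in THF at −78 °C gives [2,5-bis(benzyloxy)-4-methoxyphenyl]lithium F3. Transmetalation with ZnCl2 gives [2,5-bis(benzyloxy)-4-methoxyphenyl]zinc chloride F4. F4 couples with 4 under Pd(PPh3)4 in THF at room temperature, where only the iodide should react, and the route is rejoined at 9.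

**Step 3.** The likely failure is sluggish substitution at C3, because the iodide and the carbonyl deactivate the ring, so that radical bromination of the methoxymethyl group takes over. The fallback replaces substitution by addition–elimination and sets out from 3. Br2 in CH2Cl2 at 0 °C adds across the O1–C2=C3 enol ether to give 2,3-dibromo-6-iodo-5-methoxy-2-(methoxymethyl)-2,3-dihydro-4H-pyran-4-one F5. Et3N then removes the acidic C3 hydrogen and expels the C2 bromide, and the route is rejoined at 4.

**Step 12.** The likely failures are over-reduction of the chromone (saturation of C2=C3) while the hindered 2'-benzyl ether cleaves slowly, and air oxidation of the hydroquinone during isolation. The fallback is a non-reductive cleavage that sets out from 20. BCl3 with pentamethylbenzene as cation scavenger in CH2Cl2 at −78 °C removes both benzyl groups and gives 21 directly. The cold, short exposure is meant to spare the C3 methyl ether next to the carbonyl. No new compound is made.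

## Further compounds

F1 | step 10 | phenyl 2-{6-[2,5-bis(benzyloxy)-4-methoxyphenyl]-5-methoxy-4-oxo-3-vinyl-4H-pyran-2-yl}-2-methoxyacetate (racemic) | COC(C(=O)Oc1ccccc1)c1oc(-c2cc(OCc3ccccc3)c(OC)cc2OCc2ccccc2)c(OC)c(=O)c1C=C
F2 | step 9 | tert-butyl 2-{6-[2,5-bis(benzyloxy)-4-methoxyphenyl]-5-methoxy-4-oxo-3-vinyl-4H-pyran-2-yl}-2-methoxyacetate (racemic) | COC(C(=O)OC(C)(C)C)c1oc(-c2cc(OCc3ccccc3)c(OC)cc2OCc2ccccc2)c(OC)c(=O)c1C=C
F3 | step 7 | [2,5-bis(benzyloxy)-4-methoxyphenyl]lithium | COc1cc(OCc2ccccc2)c([Li])cc1OCc1ccccc1
F4 | step 7 | [2,5-bis(benzyloxy)-4-methoxyphenyl]zinc chloride | COc1cc(OCc2ccccc2)c([Zn]Cl)cc1OCc1ccccc1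
F5 | step 3 | 2,3-dibromo-6-iodo-5-methoxy-2-(methoxymethyl)-2,3-dihydro-4H-pyran-4-one (racemic, mixture of diastereomers) | COCC1(Br)OC(I)=C(OC)C(=O)C1Br
F0 | step 12 | none | none
A1 | alternative 1 | 1-[3,4-dimethoxy-2-(methoxymethoxy)phenyl]-3-[2,5-bis(benzyloxy)-4-methoxyphenyl]-2-methoxypropane-1,3-dione (racemic, labile centre) | COCOc1c(C(=O)C(OC)C(=O)c2cc(OCc3ccccc3)c(OC)cc2OCc2ccccc2)ccc(OC)c1OC
A2 | alternative 1 | 1,4-bis(benzyloxy)-2-iodo-5-methoxybenzene | COc1cc(OCc2ccccc2)c(I)cc1OCc1ccccc1
A3 | alternative 1 | 1-[3,4-dimethoxy-2-(methoxymethoxy)phenyl]-2-methoxyethan-1-one | COCC(=O)c1ccc(OC)c(OC)c1OCOC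
A4 | alternative 1 | carbon monoxide | [C-]#[O+]
A5 | alternative 2 | 2'-O-(tert-butyldimethylsilyl) diplotrin A | COc1cc(O[Si](C)(C)C(C)(C)C)c(-c2oc3c(OC)c(OC)ccc3c(=O)c2OC)cc1O
A6 | alternative 2 | 2-ethynyl-3,7,8-trimethoxy-4H-chromen-4-one | C#Cc1oc2c(OC)c(OC)ccc2c(=O)c1OC
A7 | alternative 2 | tert-butyl[(4-methoxyfuran-2-yl)oxy]dimethylsilane | COc1coc(O[Si](C)(C)C(C)(C)C)c1
A8 | alternative 2 | 2-[1-(tert-butyldimethylsilyloxy)-5-methoxy-7-oxabicyclo[2.2.1]hepta-2,5-dien-2-yl]-3,7,8-trimethoxy-4H-chromen-4-one (racemic) | CC(C)(C)[Si](C)(C)OC12OC(C=C1c1oc3c(OC)c(OC)ccc3c(=O)c1OC)C(OC)=C2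
A9 | alternative 3 | 2-[2,5-bis(benzyloxy)-4-methoxyphenyl]-7,8-dimethoxy-4H-chromen-4-one | COc1cc(OCc2ccccc2)c(-c2cc(=O)c3ccc(OC)c(OC)c3o2)cc1OCc1ccccc1
A10 | alternative 3 | 6-iodo-2,3-dimethoxyphenol | COc1ccc(I)c(O)c1OC
A11 | alternative 3 | 1,4-bis(benzyloxy)-2-ethynyl-5-methoxybenzene | C#Cc1cc(OCc2ccccc2)c(OC)cc1OCc1ccccc1
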